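| flask | G | E | J | remark | time |
|---|---|---|---|---|---|
| ash | 0.077 M | 0.11 M | 0.154 M | run made earlier |  |
| birch | 0.077 M | 0.32 M | 0.154 M | run made earlier |  |
| Tuesday's | 0.077 M | 0.0924 M | 0.154 M |  | 3.0 h |
| Monday's | 0.077 M | 0.193 M | 0.154 M |  | 3.0 h |
| Saturday's | 0.077 M | 0.231 M | 0.154 M |  | 3.0 h |

| run | time / min | L / % | G / % |
|---|---|---|---|
| ash | 25.0 | 0.3 | 93.3 |
| ash | 50.0 | 0.5 | 89.5 |
| ash | 60.0 | 0.8 | 87.8 |
| ash | 90.0 | 1.9 | 84.5 |
| birch | 8.00 | 0 | 93.5 |
| birch | 15.0 | 0.4 | 88.0 |
| birch | 40.0 | 5.0 | 75.1 |
| birch | 90.0 | 13.3 | 59.5 |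

(each reading ± 0.3 percentage points)

- a species is counted by the G in it: one Z counts as two
- amounts and yields of L count Z too
- steps that have been proposed: G + E <-> J + D; D + E <-> J + L; G + L <-> Z; E <-> Q
- in an amount of L, one Z counts as one L

- final L, as a percentage of the G charged, for each flask in turn (Tuesday's, Monday's, Saturday's)

- If you take over these flasks, start from what I put in: G, then J at twice the G charge, and E at 1.20, 2.51 and 3.00 of the G charge in Tuesday's, Monday's and Saturday's.
- Ash and birch, at 1.43 and 4.16, were my two ends. Monday's and Saturday's lay between them, while Tuesday's lay a little below ash, so there I extrapolated.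
- At 90.0 min ash held L 1.9% and birch 13.3%. That gave 1.82 for the E exponent, an apparent order in E: the logarithm of the ratio of L at one time over the logarithm of the ratio of E charges, between flasks charged with the same G and the same J. It is a reading, and ash's L, good to 0.3 percentage points, is the smaller of its two numbers.
- Birch's L grew from 40.0 min to 90.0 min as time to the power 1.21, so I multiplied by 2.31 to reach 3.0 h.
- Joining the two, I expected L of 3.19%, 12.2% and 16.9% in Tuesday's, Monday's and Saturday's. That took two ratios and no stepping.
- I asked that the charges of G and J not be touched, since the exponent was read with both at these same charges.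
- The forecast gave 3.5%, 11.5% and 15%, “where L scales as about E^1.8”. I stood lower on Tuesday's and higher on Saturday's.

    G + E ⇌ J + D (K = 1.60, k = 4.80 × 10⁻⁴ /M/s)
    D + E ⇌ J + L (K = 23.0, k = 6.90 × 10⁻⁴ /M/s)
    G + L ⇌ Z, settled at all times (K = 6.60 /M)
    E ⇌ Q (K = 0.830, k = 2.10 × 10⁻⁴ /s)

The flasks gave L 3.53%, 12.3% and 16.2% in Tuesday's, Monday's and Saturday's. Carried from ash, the E exponent gave 5.29% for Monday's at 1.50 h, where 5.51% stood, and 7.34% for Saturday's, where 7.50% stood. In Tuesday's, half of the turnover of G + E to J + D was done by 0.880 h, but half of that of D + E to J + L not until 1.74 h. At 3.00 h Tuesday's D was being made 1.99 times as fast as it was used up, each step taken net, and D stood at 14.9% against L at 3.53%.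

The numbers in the tables were computed with made-up constants, noise included.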